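The cyclohexenone ring C1–C2–C3–C4–C10–C11 is treated as a formal [4+2] adduct of the four-carbon unit C11–C1–C2–C3 across C4=C10 of a cycloheptene. Because C11 and C4 are already joined through C5, the same event also closes the cyclobutane C4–C5–C11–C10. The key step is therefore a one-pot double Michael cascade of an ynone silyl enol ether onto a ring nitroalkene (nitro as traceless activator at C4), which forms C10–C11 and C3–C4 and turns a monocyclic cycloheptenone into the tricyclic core. The C5 stereocentre, relayed from bought (S)-but-3-en-2-ol by Ireland–Claisen rearrangement, controls C4, C10 and C11.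

Key step: step 10

Remark (locants): longipinane numbering is used for all tricyclic compounds and for the same atoms in their precursors. The cyclobutane is C4–C5–C11–C10; the bridge C1(=O)–C2=C3(CH3) joins C11 to C4; the bridge C6(CH3)2–C7–C8–C9 joins C5 to C10; C10 carries a methyl.
Remark (assumption): compounds 1, 2, 4, 9, 14, 25 and 27 are taken as commercial.

Step 1
Reactants: 1 (S)-but-3-en-2-ol; 2 4,4-diethoxybut-1-ene
Product: 3 (2S,3E)-6,6-diethoxyhex-3-en-2-ol
Conditions: second-generation Hoveyda–Grubbs catalyst RuCl2(=CH-C6H4-2-O-i-Pr)(H2IMes) (3 mol %), 1 in excess, CH2Cl2, 40 °C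
Reagents that add atoms: none
Why: Olefin cross-metathesis of a secondary allylic alcohol with an unhindered terminal alkene should give the (E)-alkene with loss of ethene, leaving the bought (S)-carbinol centre untouched.

Step 2
Reactants: 3 (2S,3E)-6,6-diethoxyhex-3-en-2-ol; 4 2-methylpropanoyl chloride
Product: 5 (2S,3E)-6,6-diethoxyhex-3-en-2-yl 2-methylpropanoate
Conditions: pyridine, DMAP (cat.), CH2Cl2, 0 °C to rt
Reagents that add atoms: none
Why: O-acylation of the allylic alcohol with an acid chloride proceeds with retention at the carbinol centre.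

Step 3
Reactants: 5 (2S,3E)-6,6-diethoxyhex-3-en-2-yl 2-methylpropanoate
Product: 8 (3R,4E)-3-(2,2-diethoxyethyl)-2,2-dimethylhex-4-enoic acid, via silyl ketene acetal 6 (not isolated), via trimethylsilyl ester 7 (not isolated)
Conditions: LiN(i-Pr)2, Me3SiCl, THF, −78 °C to 60 °C; then H2O/THF, rt
Reagents that add atoms: none
Why: Ireland–Claisen rearrangement through a chair transition state with the carbinol methyl equatorial should transfer the (S)-carbinol centre to the new (R)-centre (C5 of the target), create the quaternary C6 and leave an (E)-propenyl group; the symmetric dimethylketene acetal removes any enolate-geometry issue.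

Step 4
Reactants: 8 (3R,4E)-3-(2,2-diethoxyethyl)-2,2-dimethylhex-4-enoic acid; 9 4-bromo-2-methylbut-1-ene
Product: 11 (7R,8E)-7-(2,2-diethoxyethyl)-2,6,6-trimethyldeca-1,8-dien-5-one, via 3-methylbut-3-enyllithium 10 (not isolated)
Conditions: 9 (2.5 equiv), t-BuLi (5 equiv), Et2O, −78 °C; then 8, −78 to 0 °C; H2O
Reagents that add atoms: none
Why: Addition of an alkyllithium (from bromine–lithium exchange) to the lithium carboxylate gives a gem-diolate that releases the ketone only on work-up, so over-addition is avoided and no stereocentre is touched.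

Step 5
Reactants: 11 (7R,8E)-7-(2,2-diethoxyethyl)-2,6,6-trimethyldeca-1,8-dien-5-one
Product: 12 (3R)-3-(2,2-diethoxyethyl)-2,2,5-trimethylcyclohept-4-en-1-one
Conditions: second-generation Grubbs catalyst RuCl2(=CHPh)(H2IMes)(PCy3) (5 mol %), toluene (0.005 M), 80 °C
Reagents that add atoms: none
Why: Ring-closing metathesis between the propenyl group and the 1,1-disubstituted alkene, helped by the gem-dimethyl group, should close the trisubstituted cycloheptene (the C4=C10 bond) with loss of propene.

Step 6
Reactants: 12 (3R)-3-(2,2-diethoxyethyl)-2,2,5-trimethylcyclohept-4-en-1-one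
Product: 13 [(1R)-3,7,7-trimethyl-6-oxocyclohept-2-en-1-yl]acetaldehyde
Conditions: pyridinium p-toluenesulfonate (cat.), acetone/H2O, 50 °C
Reagents that add atoms: water, O
Why: Mild acid-catalysed acetal hydrolysis liberates the aldehyde; C5 is not alpha to a carbonyl and cannot epimerise.

Step 7
Reactants: 13 [(1R)-3,7,7-trimethyl-6-oxocyclohept-2-en-1-yl]acetaldehyde; 14 prop-1-yn-1-ylmagnesium bromide
Product: 15 1-[(1R)-3,7,7-trimethyl-6-oxocyclohept-2-en-1-yl]pent-3-yn-2-ol (both carbinol epimers)
Conditions: THF, −78 °C; H2O
Reagents that add atoms: none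
Why: Grignard addition at low temperature is chemoselective for the aldehyde over the ketone flanked by a quaternary carbon; the new carbinol centre is destroyed in step 8, so its configuration is irrelevant.

Step 8
Reactants: 15 1-[(1R)-3,7,7-trimethyl-6-oxocyclohept-2-en-1-yl]pent-3-yn-2-ol
Product: 16 1-[(1R)-3,7,7-trimethyl-6-oxocyclohept-2-en-1-yl]pent-3-yn-2-one
Conditions: Dess–Martin periodinane, CH2Cl2, 0 °C to rt
Reagents that add atoms: none
Why: Dess–Martin oxidation of the propargylic alcohol gives the ynone under neutral conditions that leave the alkene and the ketone untouched.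

Step 9
Reactants: 16 1-[(1R)-3,7,7-trimethyl-6-oxocyclohept-2-en-1-yl]pent-3-yn-2-one
Product: 17 1-[(1S)-3,7,7-trimethyl-2-nitro-6-oxocyclohept-2-en-1-yl]pent-3-yn-2-one
Conditions: AgNO2 (3 equiv), TEMPO (0.4 equiv), 4 Å molecular sieves, ClCH2CH2Cl, 70 °C
Reagents that add atoms: silver nitrite, [Ag+].[O-]N=O
Why: Radical C–H nitration of an alkene: nitrogen dioxide from AgNO2 should add to the less substituted alkene carbon C4, and TEMPO-mediated loss of the now acidic C4 hydrogen restores the double bond as the conjugated nitroalkene; no stereocentre is formed.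

Step 10
Reactants: 17 1-[(1S)-3,7,7-trimethyl-2-nitro-6-oxocyclohept-2-en-1-yl]pent-3-yn-2-one
Product: 20 4-nitrolongipin-2-ene-1,7-dione (C5, C10, C11 configured as in 29), via silyl enol ether 18 (not isolated), via silyl nitronate 19 (not isolated)
Conditions: Me3SiOTf (1.3 equiv), i-Pr2NEt (1.2 equiv), CH2Cl2, −78 to −20 °C; then Bu4N[Ph3SiF2] (1.2 equiv), THF, −20 to 0 °C; aq. NH4Cl
Reagents that add atoms: none
Why: Proposed new method: Soft enolisation at C11 (the only alpha-methylene of the ynone; the C7 ketone is shielded by the quaternary C6) gives silyl enol ether 18, which, catalysed by the residual Me3SiOTf, adds Mukaiyama–Michael fashion to C10 of the O-silyl-activated nitroalkene (4-exo-trig, closing the cyclobutane C4–C5–C11–C10) to give silyl nitronate 19; fluoride then frees the nitronate, whose carbon C4 adds to C3 of the ynone (6-endo-dig, closing the cyclohexenone C1–C2–C3–C4–C10–C11), and protonation of the allenolate on work-up gives the enone. The closest known reaction types are the intramolecular double Michael reaction and the Lewis-acid-promoted conjugate addition of silyl enol ethers to nitroalkenes; new is the one-carbon tether (C5) between donor and acceptor, which makes the first addition a four-membered ring closure. That closure is expected to be feasible because the change from an enol ether to a nitronate pays for much of the ring strain and because the second, strongly exergonic addition removes the strained intermediate irreversibly. The new stereocentres C10, C11 and C4 are all set by C5: C11 is tied to C5 and can reach C10 only on the ring face that carries the side chain, and the C1–C3 bridge can then reach C4 only on the same face of the new cyclobutane (a wrongly oriented acyl group at C11 can epimerise by enolisation before the second closure). The selectivity needed is reaction of the ketone donor instead of gamma-deprotonation of the nitroalkene (C10-methyl, C9) to an allyl nitronate, and it is secured by making the first C–C bond under non-basic silyl triflate conditions and releasing an anion only after the nitroalkene has been consumed.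

Step 11
Reactants: 20 4-nitrolongipin-2-ene-1,7-dione
Product: 21 longipin-2-ene-1,7-dione (C4, C5, C10, C11 as in 29)
Conditions: Bu3SnH, (PhSe)2 (10 mol %), AIBN (cat.), benzene, 80 °C
Reagents that add atoms: none
Why: Radical denitration of a tertiary nitroalkane in a Bu3SnH chain; the bridgehead radical at C4 can accept hydrogen only in the position of the departed nitro group, and catalytic PhSeH (from (PhSe)2) supplies a fast hydrogen-atom transfer that should outrun opening of the cyclobutane.

Step 12
Reactants: 21 longipin-2-ene-1,7-dione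
Product: 22 longipina-2,8-diene-1,7-dione
Conditions: IBX, DMSO/fluorobenzene, 70 °C
Reagents that add atoms: none
Why: IBX dehydrogenation of a ketone to its enone; the C7 ketone has alpha hydrogens only at C8 (C6 is quaternary) and the C11 hydrogen next to C1 is a bridgehead hydrogen that cannot enolise, so only the C8=C9 bond can form.

Step 13
Reactants: 22 longipina-2,8-diene-1,7-dione
Product: 24 (9R)-9-hydroxylongipin-2-ene-1,7-dione, via pinacol boronate 23 (not isolated)
Conditions: CuCl (5 mol %), NaOt-Bu (10 mol %), (R)-DTBM-SEGPHOS (6 mol %; antipode if needed), B2pin2, MeOH, THF, rt; then H2O2, pH 7 phosphate buffer, 0 °C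
Reagents that add atoms: hydrogen peroxide, OO
Why: Copper-catalysed enantioselective conjugate borylation of a cyclic enone followed by stereoretentive C–B oxidation; the beta,beta-disubstituted C2=C3 enone is too hindered to compete, and because the cycloheptenone lies in the local mirror plane of the bicyclo[4.1.1]octane unit the face at C9 is expected to be set by the chiral ligand (antipode chosen for boron delivery syn to C11).

Step 14
Reactants: 24 (9R)-9-hydroxylongipin-2-ene-1,7-dione; 25 (E)-2-methylbut-2-enal
Product: 26 (7R,9R)-7-hydroxy-9-[(E)-2-methylbut-2-enoyloxy]longipin-2-en-1-one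
Conditions: SmI2 (0.3 equiv), 25 (5 equiv), THF, −10 °C
Reagents that add atoms: none
Why: Evans–Tishchenko reaction: the samarium-bound hemiacetal formed from the C9 hydroxyl and the aldehyde delivers hydride intramolecularly to the C7 ketone, which should give the 1,3-anti (trans) 7-hydroxy compound and place the tigloyl ester on O9 in the same event, leaving the C1 enone untouched.

Step 15
Reactants: 26 (7R,9R)-7-hydroxy-9-[(E)-2-methylbut-2-enoyloxy]longipin-2-en-1-one; 27 (Z)-2-methylbut-2-enoic acid
Product: 29 (4R,5S,7R,9R,10R,11R)-7-[(Z)-2-methylbut-2-enoyloxy]-9-[(E)-2-methylbut-2-enoyloxy]longipin-2-en-1-one, via mixed anhydride 28 (not isolated)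
Conditions: 27, 2,4,6-trichlorobenzoyl chloride, Et3N, toluene, rt; then 26, 80 °C
Reagents that add atoms: none
Why: Yamaguchi-type esterification through the mixed anhydride without a nucleophilic catalyst, conditions under which the (Z)-2-methylbut-2-enoyl group is expected to be transferred without isomerisation to the (E)-isomer; configuration at C7 is retained.

Compound list
1 | (S)-but-3-en-2-ol | C[C@H](O)C=C | starting material
2 | 4,4-diethoxybut-1-ene | C=CCC(OCC)OCC | starting material
3 | (2S,3E)-6,6-diethoxyhex-3-en-2-ol | C[C@H](O)/C=C/CC(OCC)OCC | intermediate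
4 | 2-methylpropanoyl chloride | CC(C)C(Cl)=O | starting material
5 | (2S,3E)-6,6-diethoxyhex-3-en-2-yl 2-methylpropanoate | C[C@H](OC(=O)C(C)C)/C=C/CC(OCC)OCC | intermediate
6 | trimethylsilyl ketene acetal of 5 | C[C@H](OC(O[Si](C)(C)C)=C(C)C)/C=C/CC(OCC)OCC | intermediate (not isolated)
7 | trimethylsilyl (3R,4E)-3-(2,2-diethoxyethyl)-2,2-dimethylhex-4-enoate | C/C=C/[C@@H](CC(OCC)OCC)C(C)(C)C(=O)O[Si](C)(C)C | intermediate (not isolated)
8 | (3R,4E)-3-(2,2-diethoxyethyl)-2,2-dimethylhex-4-enoic acid | C/C=C/[C@@H](CC(OCC)OCC)C(C)(C)C(O)=O | intermediate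
9 | 4-bromo-2-methylbut-1-ene | C=C(C)CCBr | starting material
10 | (3-methylbut-3-en-1-yl)lithium | [Li]CCC(C)=C | intermediate (not isolated)
11 | (7R,8E)-7-(2,2-diethoxyethyl)-2,6,6-trimethyldeca-1,8-dien-5-one | C/C=C/[C@@H](CC(OCC)OCC)C(C)(C)C(=O)CCC(C)=C | intermediate
12 | (3R)-3-(2,2-diethoxyethyl)-2,2,5-trimethylcyclohept-4-en-1-one | CC1=C[C@@H](CC(OCC)OCC)C(C)(C)C(=O)CC1 | intermediate
13 | [(1R)-3,7,7-trimethyl-6-oxocyclohept-2-en-1-yl]acetaldehyde | CC1=C[C@@H](CC=O)C(C)(C)C(=O)CC1 | intermediate
14 | prop-1-yn-1-ylmagnesium bromide | CC#C[Mg]Br | starting material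
15 | 1-[(1R)-3,7,7-trimethyl-6-oxocyclohept-2-en-1-yl]pent-3-yn-2-ol (both carbinol epimers) | CC#CC(O)C[C@@H]1C=C(C)CCC(=O)C1(C)C | intermediate
16 | 1-[(1R)-3,7,7-trimethyl-6-oxocyclohept-2-en-1-yl]pent-3-yn-2-one | CC#CC(=O)C[C@@H]1C=C(C)CCC(=O)C1(C)C | intermediate
17 | 1-[(1S)-3,7,7-trimethyl-2-nitro-6-oxocyclohept-2-en-1-yl]pent-3-yn-2-one | CC#CC(=O)C[C@@H]1C([N+](=O)[O-])=C(C)CCC(=O)C1(C)C | intermediate
18 | trimethylsilyl enol ether of 17 (C11=C1–OSiMe3) | CC#CC(O[Si](C)(C)C)=C[C@@H]1C([N+](=O)[O-])=C(C)CCC(=O)C1(C)C | intermediate (not isolated)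
19 | trimethylsilyl nitronate of 1-(1,5,5-trimethyl-8-nitro-4-oxobicyclo[4.1.1]octan-7-yl)but-2-yn-1-one | O=C(C#CC)[C@H]1[C@]2(C)CCC(=O)C(C)(C)[C@H]1C2=[N+]([O-])O[Si](C)(C)C | intermediate (not isolated)
20 | 4-nitrolongipin-2-ene-1,7-dione | O=C1CC[C@@]2(C)[C@@H]3C(=O)C=C(C)[C@@]2([N+](=O)[O-])[C@@H]3C1(C)C | intermediate
21 | longipin-2-ene-1,7-dione | O=C1CC[C@@]2(C)[C@@H]3C(=O)C=C(C)[C@H]2[C@@H]3C1(C)C | intermediate
22 | longipina-2,8-diene-1,7-dione | O=C1C=C[C@@]2(C)[C@@H]3C(=O)C=C(C)[C@H]2[C@@H]3C1(C)C | intermediate
23 | (9R)-9-(4,4,5,5-tetramethyl-1,3,2-dioxaborolan-2-yl)longipin-2-ene-1,7-dione | O=C1C[C@@H](B5OC(C)(C)C(C)(C)O5)[C@@]2(C)[C@@H]3C(=O)C=C(C)[C@H]2[C@@H]3C1(C)C | intermediate (not isolated)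
24 | (9R)-9-hydroxylongipin-2-ene-1,7-dione | O=C1C[C@@H](O)[C@@]2(C)[C@@H]3C(=O)C=C(C)[C@H]2[C@@H]3C1(C)C | intermediate
25 | (E)-2-methylbut-2-enal | C/C=C(\C)C=O | starting material
26 | (7R,9R)-7-hydroxy-9-[(E)-2-methylbut-2-enoyloxy]longipin-2-en-1-one | O[C@@H]1C[C@@H](OC(=O)/C(C)=C/C)[C@@]2(C)[C@@H]3C(=O)C=C(C)[C@H]2[C@@H]3C1(C)C | intermediate
27 | (Z)-2-methylbut-2-enoic acid | C/C=C(/C)C(=O)O | starting material
28 | (Z)-2-methylbut-2-enoic 2,4,6-trichlorobenzoic anhydride | C/C=C(/C)C(=O)OC(=O)c1c(Cl)cc(Cl)cc1Cl | intermediate (not isolated)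
29 | (4R,5S,7R,9R,10R,11R)-7-[(Z)-2-methylbut-2-enoyloxy]-9-[(E)-2-methylbut-2-enoyloxy]longipin-2-en-1-one | C/C=C(/C)C(=O)O[C@@H]1C[C@@H](OC(=O)/C(C)=C/C)[C@@]2(C)[C@@H]3C(=O)C=C(C)[C@H]2[C@@H]3C1(C)C | target

Total step count: 15. Longest linear sequence: 15 steps (1 and 2 to 29).

Steps most likely to fail

Step 10 (proposed new method). The cascade may stall after the first bond, the strained four-membered ring closure may not compete with simple loss of the silyl enol ether, or proton transfer may turn the nitroalkene into its allyl nitronate, which then adds to the ynone through C4 alone and closes only the six-membered ring. Fallback, setting out from 17 and returning to 20: the two bonds are made in separate operations of known type. Silyl enol ether 18 is prepared and isolated (Me3SiOTf, Et3N), then added to the nitroalkene under SnCl4 in CH2Cl2 at −78 °C (Lewis-acid-promoted conjugate addition of a silyl enol ether to a nitroalkene) with aqueous work-up, to give 1-(1,5,5-trimethyl-8-nitro-4-oxobicyclo[4.1.1]octan-7-yl)but-2-yn-1-one F1. A catalytic amount of DBU in MeCN then closes F1 by intramolecular nitro-Michael addition to the ynone, giving 20.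

Step 9. The nitrogen dioxide radical may attack the wrong alkene carbon, an allylic instead of the C4 hydrogen may be lost (giving allylic nitro isomers), or nitrite may add to the ynone. Fallback, setting out from 16 and returning to 17: addition–elimination instead of direct C–H nitration. Nitryl iodide made in the flask (AgNO2, I2, Et2O, rt) adds across C4=C10 to give 1-(3-iodo-3,7,7-trimethyl-2-nitro-6-oxocycloheptyl)pent-3-yn-2-one F2 (nitro on C4, iodine on the tertiary C10). Elimination of hydrogen iodide with pyridine in CH2Cl2 at 0 °C then gives 17.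

Step 13. Facial discrimination at C9 may be poor because the two faces of the cycloheptenone are nearly mirror-related, and the catalyst may be mismatched or slowed by the neighbouring quaternary C10. Fallback, setting out from 22 and returning to 24: catalytic asymmetric nucleophilic epoxidation of the C8=C9 enone (La(O-i-Pr)3, the BINOL enantiomer delivering the 8S,9S epoxide, Ph3As=O, t-BuOOH, THF) gives (8,9)-epoxylongipin-2-ene-1,7-dione F3. Reductive opening of the epoxy ketone at C8 with Na[PhSeB(OEt)3] (from (PhSe)2 and NaBH4 in EtOH, AcOH, 0 °C) then gives the β-hydroxy ketone 24.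

Further compounds
F1 | step 10 | 1-(1,5,5-trimethyl-8-nitro-4-oxobicyclo[4.1.1]octan-7-yl)but-2-yn-1-one (either epimer at the nitro-bearing carbon) | O=C(C#CC)[C@H]1[C@]2(C)CCC(=O)C(C)(C)[C@H]1C2[N+](=O)[O-]
F2 | step 9 | 1-(3-iodo-3,7,7-trimethyl-2-nitro-6-oxocycloheptyl)pent-3-yn-2-one (C5 as in 16) | CC#CC(=O)C[C@@H]1C([N+](=O)[O-])C(C)(I)CCC(=O)C1(C)C
F3 | step 13 | (8,9)-epoxylongipin-2-ene-1,7-dione (epoxide oxygen on the C11 face) | O=C1[C@H]2O[C@H]2[C@@]3(C)[C@@H]4C(=O)C=C(C)[C@H]3[C@@H]4C1(C)C
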